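**Retrosynthetic overview**

1. Target 23 ⇐ ethylidenation of aldehyde 22 ⇐ oxidation and methanolysis of macrolactone 20, in which the C13 carboxyl is esterified by C8' of the side chain (temporary ring).
2. 20 ⇐ transannular Diels–Alder reaction (rings C and D; bonds C6–C10 and C5–C13) of the 17-membered dienoate lactone 19 ⇐ ring closure through the C9–C10 bond by hydroboration/B-alkyl Suzuki–Miyaura coupling of bicyclo[4.2.0]octadiene 17.
3. 17 ⇐ Corey–Winter unveiling of the ring-B diene from a cis-diol ⇐ ring A by asymmetric keteniminium [2+2] cycloaddition onto the acetonide of cis-cyclohexa-3,5-diene-1,2-diol, so ring B is a dearomatised benzene.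
4. Enabling feature: C9 is an isolated CH2 between C8 (ring A) and C10, and C10–C11=C12–C13(CO2Me) in ring D is the retron of an (E,E)-dienoate adding to C5=C6. Opening ring D therefore makes C9–C10 an sp3–sp2 bond, and the C13 ester and the saturated C1'–C8' chain on C1 can be tied into a strain-free lactone, which turns that bond formation into a ring closure.
5. Order of ring formation: B (from the arene) → A → 17-membered lactone (temporary, closed by C9–C10) → C and D (one cycloaddition) → lactone opened.

Key step: step 11

Locants: the target numbering is used for all intermediates. Ring A = cyclobutane C1–C2–C7–C8 (C1 carries the side chain C1'–C10'); ring B = C2–C3=C4–C5–C6–C7; ring C = C6–C7–C8–C9–C10; ring D = C5–C6–C10–C11=C12–C13 (C13 carries CO2Me). Exo and endo mean the ring-A face turned away from or toward ring B.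

The enantiomer of the trans-2,5-dimethylpyrrolidine auxiliary that selects the enantiotopic alkene leading to 12 as drawn is used in step 4.

**Route**

Step 1
Reactants: 1 ethyl (E)-4-oxobut-2-enoate
Product: 2 ethyl (2E,4E)-5-iodopenta-2,4-dienoate
Conditions: CrCl2, CHI3, THF, 0 °C
Reagents that add atoms: iodoform, IC(I)I
Why: Takai olefination: the geminal dichromium reagent from CHI3 and CrCl2 adds only to the aldehyde and anti-elimination should give the (E)-vinyl iodide, the enoate geometry being untouched.

Step 2
Reactants: 2 ethyl (2E,4E)-5-iodopenta-2,4-dienoate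
Product: 3 (2E,4E)-5-iodopenta-2,4-dienoic acid
Conditions: LiOH, THF/H2O, 0 °C; then aq. HCl
Reagents that add atoms: lithium hydroxide (hydroxide oxygen), [Li+].[OH-]
Why: Saponification of the ethyl ester; the conjugated vinyl iodide is inert to cold hydroxide and no stereocentre is involved.

Step 3
Reactants: 4 cis-cyclohexa-3,5-diene-1,2-diol
Product: 5 acetonide of 4 (cis-2,2-dimethyl-3a,7a-dihydro-1,3-benzodioxole)
Conditions: 2,2-dimethoxypropane, TsOH·H2O (cat.), acetone, 0 °C
Reagents that add atoms: 2,2-dimethoxypropane, COC(C)(C)OC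
Why: Acid-catalysed transacetalisation of the cis-diol, run cold so that the dihydrodiol does not dehydrate to phenol; the acetonide later shields one face of the diene.

Step 4
Reactants: 6 10-bromodecanoic acid; 7 trans-2,5-dimethylpyrrolidine (enantiomer giving ketone 12)
Product: 9 10-bromodecanoyl amide of 7, via 10-bromodecanoyl chloride 8 (not isolated)
Conditions: (COCl)2, DMF (cat.), CH2Cl2, 0 °C to rt; then 7, Et3N, CH2Cl2, 0 °C
Reagents that add atoms: none
Why: Acyl chloride formation and amidation (Schotten–Baumann type) attach the C2-symmetric amine that will steer the cycloaddition; no new stereocentre.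

Step 5
Reactants: 9 10-bromodecanoyl amide of 7; 5 acetonide of 4
Product: 12 exo ketone (ring A cyclobutanone C8=O cis-fused to ring B; 8-bromooctyl at C1 exo; C5/C6 acetonide anti to ring A), via keteniminium triflate 10 (not isolated), via cyclobutaniminium triflate 11 (not isolated)
Conditions: Tf2O, 2,6-di-tert-butyl-4-methylpyridine, 5 (2.5 equiv), ClCH2CH2Cl, −20 to 40 °C; aq. NaHCO3, 40 °C; DBU (cat.), CH2Cl2, rt
Reagents that add atoms: water, O
Why: Keteniminium–alkene [2+2] cycloaddition: the keteniminium ion from amide activation should add stepwise to one of the two enantiotopic cis-alkenes of the meso diene on the face opposite the acetonide, its central carbon (C8) bonding to the diene terminus (C7) and C1 to the internal carbon (C2), which sets C2 and C7 (cis fusion, ring A anti to the acetonide) while the pyrrolidine chooses the alkene and hence the absolute configuration; hydrolysis frees the ketone and DBU equilibrates C1 to the exo (thermodynamic) epimer.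

Step 6
Reactants: 12 exo ketone
Product: 13 C8-methylene compound (exocyclic C8=C9H2)
Conditions: Cp2TiMe2, PhMe/THF, 65 °C, dark
Reagents that add atoms: Cp2TiMe2 (bis(cyclopentadienyl)dimethyltitanium), [CH3-].[CH3-].[Ti+4].c1cc[cH-]c1.c1cc[cH-]c1
Why: Carbonyl methylenation with Cp2TiMe2 (titanium methylidene, Wittig-like but non-basic), so that the C1 stereocentre next to the carbonyl, the alkyl bromide and the acetonide are left alone.

Step 7
Reactants: 13 C8-methylene compound; 3 (2E,4E)-5-iodopenta-2,4-dienoic acid
Product: 14 C8' ester of 13 with acid 3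
Conditions: Cs2CO3, NaI (cat.), DMF, 40 °C
Reagents that add atoms: none
Why: SN2 O-alkylation of the caesium carboxylate of 3 by the primary bromide, which ties the future C13 carboxyl to C8' of the side chain; no stereocentre is touched.

Step 8
Reactants: 14 C8' ester
Product: 15 C5/C6 cis-diol
Conditions: AcOH/THF/H2O (3:1:1), 40 °C
Reagents that add atoms: none
Why: Acid-catalysed acetal hydrolysis frees the cis-diol under conditions that leave the ester, the vinyl iodide and the exocyclic alkene intact.

Step 9
Reactants: 15 C5/C6 cis-diol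
Product: 16 C5/C6 cyclic thionocarbonate
Conditions: 1,1'-thiocarbonyldiimidazole, DMAP (cat.), THF, 50 °C
Reagents that add atoms: 1,1'-thiocarbonyldiimidazole, S=C(n1ccnc1)n1ccnc1
Why: Cyclic thionocarbonate formation on the cis-diol (first stage of the Corey–Winter olefination).

Step 10
Reactants: 16 C5/C6 cyclic thionocarbonate
Product: 17 ring-B diene (bicyclo[4.2.0]octa-2,4-diene with C8 methylene and the iododienoate ester chain)
Conditions: 1,3-dimethyl-2-phenyl-1,3,2-diazaphospholidine, THF, 25 °C
Reagents that add atoms: none
Why: Corey–Winter olefination in its diazaphospholidine variant: sulfur abstraction and stereospecific syn cycloreversion with loss of CO2 should give the cis C5=C6 alkene, i.e. the ring-B 1,3-diene, at room temperature, where the bicyclo[4.2.0]octadiene does not yet open by 6π electrocyclic reaction.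

Step 11
Reactants: 17 ring-B diene
Product: 20 tetracyclic macrolactone (rings A–D; C13 carbonyl bridged by oxygen to C8'), via B-alkyl-9-BBN borane 18 (not isolated), via 17-membered dienoate lactone 19 (not isolated)
Conditions: 9-BBN, THF, 0 °C to rt; slow addition to PdCl2(dppf) (15 mol %), AsPh3, Cs2CO3, DMF/THF/H2O, 1 mM, rt; aqueous work-up; PhMe, BHT, 100 °C
Reagents that add atoms: none
Why: 9-BBN hydroborates only the 1,1-disubstituted exocyclic alkene, placing boron on C9 and delivering hydrogen to C8 from the convex exo face of the cis-fused bicycle, so that C9 becomes endo and trans to the C1 chain; oxidative addition of the dienyl iodide to zerovalent palladium, transfer of the primary alkyl group from boron and reductive elimination then join C9 to C10 with retention of the (E,E)-diene, closing the 17-membered lactone 19 (macrocyclic B-alkyl Suzuki–Miyaura coupling). Heated, 19 should undergo a transannular Diels–Alder reaction, whose closest precedent is the thermal cyclisation of bicyclo[4.2.0]octa-2,4-dienes that carry an endo dienyl chain on the four-membered ring. Ring D closes as the [4+2] ring through the C5–C13 and C6–C10 bonds and ring C as the five-membered ring spanned by the tether C7–C8–C9, whereas the lactone closed through C9–C10 is a temporary ring. C5 and C6 are fixed by the tether, which can bring the diene only to the ring-A face of ring B; C10 and C13 follow from suprafacial addition of the (E,E)-dienoate (H-10 and H-13 cis) in the alignment that keeps the inner diene carbons away from ring A, which gives the trans C6–C10 ring fusion. The step needs chemoselective hydroboration (9-BBN prefers the 1,1-disubstituted alkene over the ring diene and the electron-poor dienoate), ring closure over oligomerisation (slow addition at 1 mM) and the dienoate rather than ring B as the 4π partner; the bridged adduct of the other mode is related to 20 by a Cope rearrangement (C5=C4–C3–C11–C12=C13) and is the more strained isomer.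

Step 12
Reactants: 20 tetracyclic macrolactone
Product: 21 methyl ester with 8-hydroxyoctyl chain at C1
Conditions: TsOH·H2O (10 mol %), MeOH, 60 °C
Reagents that add atoms: methanol, CO
Why: Acid-catalysed transesterification (Fischer type) opens the macrolactone to the methyl ester and frees the C8' alcohol; since no enolate is formed, the epimerisable C13 centre and the non-conjugated position of C11=C12 should be preserved.

Step 13
Reactants: 21 hydroxy methyl ester
Product: 22 aldehyde (8-oxooctyl chain at C1)
Conditions: Dess–Martin periodinane, NaHCO3, CH2Cl2, 0 °C to rt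
Reagents that add atoms: none
Why: Dess–Martin oxidation of the primary alcohol to the aldehyde under buffered, non-basic conditions.

Step 14
Reactants: 22 aldehyde
Product: 23 target (CNP0133550.1)
Conditions: CrCl2, CH3CHI2, THF, rt
Reagents that add atoms: 1,1-diiodoethane, CC(I)I
Why: Takai–Utimoto ethylidenation: the geminal dichromium reagent from 1,1-diiodoethane adds to the aldehyde and anti-elimination should give the (E)-propenyl terminus, CrCl2 being non-basic toward the C13 ester.

**Compound list**

1 | ethyl (E)-4-oxobut-2-enoate | CCOC(=O)/C=C/C=O | starting material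
2 | ethyl (2E,4E)-5-iodopenta-2,4-dienoate | CCOC(=O)/C=C/C=C/I | intermediate
3 | (2E,4E)-5-iodopenta-2,4-dienoic acid | OC(=O)/C=C/C=C/I | intermediate
4 | cis-cyclohexa-3,5-diene-1,2-diol (meso) | O[C@H]1C=CC=C[C@H]1O | starting material
5 | acetonide of 4, cis-2,2-dimethyl-3a,7a-dihydro-1,3-benzodioxole (meso) | CC1(C)O[C@H]2C=CC=C[C@H]2O1 | intermediate
6 | 10-bromodecanoic acid | OC(=O)CCCCCCCCCBr | starting material
7 | trans-2,5-dimethylpyrrolidine (one enantiomer; hand of the auxiliary not drawn here or in 9–11) | CC1CCC(C)N1 | starting material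
8 | 10-bromodecanoyl chloride | ClC(=O)CCCCCCCCCBr | intermediate (not isolated)
9 | 10-bromo-1-(trans-2,5-dimethylpyrrolidin-1-yl)decan-1-one | BrCCCCCCCCCC(=O)N1C(C)CCC1C | intermediate
10 | keteniminium triflate from 9, N-[2-(8-bromooctyl)ethenylidene]-trans-2,5-dimethylpyrrolidinium triflate | BrCCCCCCCCC=C=[N+]1C(C)CCC1C.[O-]S(=O)(=O)C(F)(F)F | intermediate (not isolated)
11 | cyclobutaniminium triflate: ring A cis-fused to ring B, C8=N+ pyrrolidinium, C5/C6 acetonide anti to ring A, C1 epimers | BrCCCCCCCCC1[C@H]2C=C[C@@H]3OC(C)(C)O[C@@H]3[C@H]2C1=[N+]1C(C)CCC1C.[O-]S(=O)(=O)C(F)(F)F | intermediate (not isolated)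
12 | exo ketone: ring A cyclobutanone (C8=O) cis-fused to ring B (C3=C4), 8-bromooctyl at C1 exo, C5/C6 cis-acetonide anti to ring A | BrCCCCCCCC[C@@H]1[C@H]2C=C[C@@H]3OC(C)(C)O[C@@H]3[C@H]2C1=O | intermediate
13 | C8-methylene analogue of 12 | BrCCCCCCCC[C@@H]1[C@H]2C=C[C@@H]3OC(C)(C)O[C@@H]3[C@H]2C1=C | intermediate
14 | (2E,4E)-5-iodopenta-2,4-dienoate ester at C8' of 13 | I/C=C/C=C/C(=O)OCCCCCCCC[C@@H]1[C@H]2C=C[C@@H]3OC(C)(C)O[C@@H]3[C@H]2C1=C | intermediate
15 | C5/C6 cis-diol from 14 | I/C=C/C=C/C(=O)OCCCCCCCC[C@@H]1[C@H]2C=C[C@H](O)[C@H](O)[C@H]2C1=C | intermediate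
16 | C5/C6 cyclic thionocarbonate | I/C=C/C=C/C(=O)OCCCCCCCC[C@@H]1[C@H]2C=C[C@@H]3OC(=S)O[C@@H]3[C@H]2C1=C | intermediate
17 | ring-B diene: cis-bicyclo[4.2.0]octa-2,4-diene, C8 methylene, C1 exo chain ending in the iododienoate ester | I/C=C/C=C/C(=O)OCCCCCCCC[C@@H]1[C@H]2C=CC=C[C@H]2C1=C | intermediate
18 | B-alkyl-9-BBN borane: boron on C9, H-8 exo, C9 endo and trans to the C1 chain | I/C=C/C=C/C(=O)OCCCCCCCC[C@@H]1[C@H]2C=CC=C[C@H]2[C@H]1CB1C2CCCC1CCC2 | intermediate (not isolated)
19 | 17-membered (E,E)-dienoate lactone spanning C1 and C8 of the bicyclo[4.2.0]octadiene | O=C1OCCCCCCCC[C@@H]2[C@H]3C=CC=C[C@H]3[C@H]2C/C=C/C=C/1 | intermediate (not isolated)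
20 | tetracyclic macrolactone: rings A–D with the target configuration, C13 carbonyl linked through oxygen to C8' | O=C5OCCCCCCCC[C@@H]1[C@H]2C=C[C@@H]3[C@@H]4[C@H]2[C@H]1C[C@H]4C=C[C@H]35 | intermediate
21 | methyl ester with 8-hydroxyoctyl chain at C1 | OCCCCCCCC[C@@H]1[C@H]2C=C[C@@H]3[C@@H]4[C@H]2[C@H]1C[C@H]4C=C[C@H]3C(=O)OC | intermediate
22 | methyl ester with 8-oxooctyl chain at C1 | O=CCCCCCCC[C@@H]1[C@H]2C=C[C@@H]3[C@@H]4[C@H]2[C@H]1C[C@H]4C=C[C@H]3C(=O)OC | intermediate
23 | CNP0133550.1, methyl ester with (E)-dec-8-enyl chain at C1 | C/C=C/CCCCCCC[C@@H]1[C@H]2C=C[C@@H]3[C@@H]4[C@H]2[C@H]1C[C@H]4C=C[C@H]3C(=O)OC | target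

**Step count and risks**

Total: 14 steps. Longest linear sequence: 11 steps (step 3 or step 4, then steps 5 to 14).

Steps most likely to fail:

1. Step 11. The ring closure at high dilution may lose to intermolecular coupling, the hydroboration of the valence-labile diene may lose its face selectivity, or the cycloaddition may partition toward the bridged mode. Fallback: the C9–C10 bond is made intermolecularly on the locked acetonide and the diene is unveiled last, so that an ordinary intramolecular Diels–Alder reaction replaces the transannular one. Setting out from 13, acid 3 is first methylated with (trimethylsilyl)diazomethane in PhMe/MeOH to methyl (2E,4E)-5-iodopenta-2,4-dienoate F1. Compound 13 is hydroborated with 9-BBN to the B-alkyl-9-BBN borane F2, which is not isolated and is coupled with F1 under PdCl2(dppf), AsPh3 and Cs2CO3 in DMF/THF/H2O at rt to the open-chain methyl dienoate acetonide F3. Aqueous AcOH gives the C5/C6 cis-diol F4, and 1,1'-thiocarbonyldiimidazole the cyclic thionocarbonate F5. 1,3-Dimethyl-2-phenyl-1,3,2-diazaphospholidine in THF at rt is chosen over hot trimethyl phosphite, which could alkylate at the primary bromide, and releases the bicyclic diene with endo dienoate chain F6. After filtration through silica, heating in PhMe at 100 °C should give, by intramolecular Diels–Alder reaction, the tetracyclic methyl ester with 8-bromooctyl chain F7. Oxidation of the primary bromide with trimethylamine N-oxide in DMSO (Ganem oxidation) returns to the route at 22.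

2. Step 5. The auxiliary may discriminate poorly between the enantiotopic alkenes of 5, or the triflic anhydride activation may degrade the acid-sensitive diene. Fallback: the cycloaddition is run without asymmetric induction and the enantiomers are separated. Setting out from 6 and diene 5, acid 6 is converted into acid chloride 8 as in step 4, and Et3N in refluxing hexane generates (8-bromooctyl)ketene F8, which is not isolated. Its thermal [2+2] cycloaddition with 5 anti to the acetonide, followed by DBU equilibration at C1, should give the racemic exo ketone F9. Preparative chromatography on a cellulose tris(3,5-dimethylphenylcarbamate) stationary phase separates the enantiomers and returns to the route at 12.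

3. Step 10. Diene 17 may not survive isolation: 6π ring opening to the cyclooctatriene and re-closure would scramble the exo/endo relationship at C1, and [1,5]-hydrogen shift or dimerisation are also possible. Fallback: the ring closure is moved ahead of the olefination so that the diene is never handled. Setting out from 14, hydroboration with 9-BBN gives the acetonide-protected B-alkyl-9-BBN borane F10, which is not isolated, and the same high-dilution Suzuki–Miyaura conditions close the acetonide-protected 17-membered dienoate lactone F11. Aqueous AcOH gives the macrocyclic cis-diol F12, and 1,1'-thiocarbonyldiimidazole the macrocyclic thionocarbonate F13. P(OMe)3 in PhMe at 110 °C (classical Corey–Winter conditions) generates 19 in situ, which should cyclise at that temperature and return to the route at 20.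

Further compounds
F1 | step 11 | methyl (2E,4E)-5-iodopenta-2,4-dienoate | COC(=O)/C=C/C=C/I
F2 | step 11 | B-alkyl-9-BBN borane from 13, boron on C9, C9 endo | BrCCCCCCCC[C@@H]1[C@H]2C=C[C@@H]3OC(C)(C)O[C@@H]3[C@H]2[C@H]1CB1C2CCCC1CCC2
F3 | step 11 | open-chain methyl (2E,4E)-dienoate acetonide: dienoate on C9, C5/C6 acetonide, 8-bromooctyl at C1 | BrCCCCCCCC[C@@H]1[C@H]2C=C[C@@H]3OC(C)(C)O[C@@H]3[C@H]2[C@H]1C/C=C/C=C/C(=O)OC
F4 | step 11 | C5/C6 cis-diol from F3 | BrCCCCCCCC[C@@H]1[C@H]2C=C[C@H](O)[C@H](O)[C@H]2[C@H]1C/C=C/C=C/C(=O)OC
F5 | step 11 | C5/C6 cyclic thionocarbonate from F4 | BrCCCCCCCC[C@@H]1[C@H]2C=C[C@@H]3OC(=S)O[C@@H]3[C@H]2[C@H]1C/C=C/C=C/C(=O)OC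
F6 | step 11 | bicyclo[4.2.0]octa-2,4-diene with endo dienoate chain on C8 and 8-bromooctyl on C1 | BrCCCCCCCC[C@@H]1[C@H]2C=CC=C[C@H]2[C@H]1C/C=C/C=C/C(=O)OC
F7 | step 11 | tetracyclic methyl ester with 8-bromooctyl chain at C1 | BrCCCCCCCC[C@@H]1[C@H]2C=C[C@@H]3[C@@H]4[C@H]2[C@H]1C[C@H]4C=C[C@H]3C(=O)OC
F8 | step 5 | (8-bromooctyl)ketene | BrCCCCCCCCC=C=O
F9 | step 5 | racemic exo ketone, both enantiomers of 12 | BrCCCCCCCC[C@@H]1[C@H]2C=C[C@@H]3OC(C)(C)O[C@@H]3[C@H]2C1=O.BrCCCCCCCC[C@H]1[C@@H]2C=C[C@H]3OC(C)(C)O[C@H]3[C@@H]2C1=O
F10 | step 10 | acetonide-protected B-alkyl-9-BBN borane from 14, boron on C9, C9 endo | I/C=C/C=C/C(=O)OCCCCCCCC[C@@H]1[C@H]2C=C[C@@H]3OC(C)(C)O[C@@H]3[C@H]2[C@H]1CB1C2CCCC1CCC2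
F11 | step 10 | acetonide-protected 17-membered dienoate lactone | O=C1OCCCCCCCC[C@@H]2[C@H]3C=C[C@@H]4OC(C)(C)O[C@@H]4[C@H]3[C@H]2C/C=C/C=C/1
F12 | step 10 | macrocyclic C5/C6 cis-diol | O=C1OCCCCCCCC[C@@H]2[C@H]3C=C[C@H](O)[C@H](O)[C@H]3[C@H]2C/C=C/C=C/1
F13 | step 10 | macrocyclic C5/C6 cyclic thionocarbonate | O=C1OCCCCCCCC[C@@H]2[C@H]3C=C[C@@H]4OC(=S)O[C@@H]4[C@H]3[C@H]2C/C=C/C=C/1
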